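**One price.** 4 questions stand on Friday's flask, and one price in E answers them.

| flask | G | E | temperature | remark | time |
|---|---|---|---|---|---|
| Friday's | 0.22 M | 0.55 M | 90 °C | the very flask that is asked about, followed so far |  |
| Thursday's | 0.11 M | 0.55 M | 75 °C | run made earlier |  |
| flask | 0.22 M | 0.550 M | 90 °C |  | 8.0 d |

| run | time / h | X / % | G / % |
|---|---|---|---|
| Friday's | 12.0 | 62 | 15 |
| Friday's | 20.0 | 67 | 15 |
| Friday's | 30.0 | 67 | 12 |
| Friday's | 60.0 | 69 | 11 |
| Friday's | 96.0 | 66 | 8 |
| Friday's | 144 | 74 | 6 |
| Thursday's | 0.500 | 2 | 95 |
| Thursday's | 2.00 | 8 | 85 |
| Thursday's | 3.00 | 12 | 78 |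
| Thursday's | 4.00 | 19 | 70 |
| Thursday's | 6.00 | 21 | 63 |
| Thursday's | 8.00 | 27 | 55 |

(each reading ± 2 percentage points)

* X, in percent of the G first charged, at 8.0 d
* the option that brings most further X ("none" if no option brings more than 2 percentage points) (zeta / delta / gamma / theta / none)
* X present, with what was taken out counted in, in percent of the G first charged, after zeta
* X present, with what was taken out counted in, in percent of the G first charged, after delta

- zeta: at 8.0 d take out 90% of the X then present, then wait 15 d
- delta: change nothing and wait 15 d more
- gamma: at 8.0 d add E, 50.0% of the amount charged, then wait 15 d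
- theta: at 8.0 d raise the temperature by 15 K, then wait 15 d

- X taken out counts as made
- additions bring no volume worth counting

**Both ends.** Thursday's flask loses G at a pace of 0.0747 /h, the share of G lost per hour over its run. Friday's flask, though hotter, loses it after 12.0 h at 0.00694 /h. G still reads about 7.00% in its last two readings, so the likely limiting reagent in Friday's flask is E, which was never read. Even Thursday's cooler pace reaches that level in 35.6 h, sooner than Friday's readings reach it at 96.0 h, so this reckoning takes Friday's flask as halted before 8.0 d.

**The price.** If Friday's flask has spent its 0.550 M of E at the halt, that E has paid for a fall in cG of 0.205 M. That gives 2.69, the E price: the amount of E a flask spends, by whatever road, for each amount of G that disappears up to its halt. X averages 69.7% over the last 3 readings, so the selectivity, the share of lost G read as X, is 0.749.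

**The options.** Gamma adds 0.275 M of E to Friday's flask, more than the 0.0414 M that its remaining G asks at that price. Gamma should therefore gain about 5.2 percentage points. Zeta, delta and theta add no E, so this reckoning keeps X at 69.7% at 8.0 d, after zeta and after delta.

**Weak link.** The halt is the weak link, since G reads 11% at 60.0 h and 6% at 144 h. That fall is 1.77 standard deviations of a difference between two readings, and X reads 66% in between, so these readings do not tell a halt from a slow creep, and this reckoning stays with the halt as its estimate.

**The forecast.** The forecast gives 72% now, within 70% to 74.5%, and 75% after zeta and 75% after delta, higher than this reckoning, and it names gamma: “Adding E finishes the remainder most surely”.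

**The result.** The flask gives X 70.2% now, 70.2% after zeta and 70.2% after delta, and gamma brings 5.4 points.

    E → D (k = 1.50 × 10⁻⁵ /s, Ea = 108 kJ/mol)
    G + 2 E → L (k = 1.10 × 10⁻⁴ /M²/s, Ea = 81.0 kJ/mol)
    G + E → X (k = 1.10 × 10⁻⁴ /M/s, Ea = 102 kJ/mol)
    (constants at 90 °C)

**Where E went.** At 192 h Friday's flask holds E 0% and G 7.19%. The path to L, which takes 2 E for each G, is the main reason X ends at 70.2%: the same flask without that path gives 92.2%. At 2.69, a neighbour of Friday's flask charged with 0.22 M of E, its other charges the same, is reckoned to turn 37.2% of its G. With E at 0% at 192 h, that neighbour has turned 52.6%, a price of 1.90, and it holds L at 5.29%.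

All runs stem from a simulated flask for substances that don't exist, and the scatter is random.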